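**Retrosynthetic overview**
1. Endgame, functional groups only: the aldehyde comes from a primary alcohol, the oxirane from Sharpless epoxidation of a 2-substituted allyl alcohol, the exocyclic methylene from Mannich/elimination, and the γ-lactone from acid closure of the C8 hydroxyl onto a tert-butyl acetate arm.
2. Key disconnection: the ring bond between the carbinol carbon C9 and the quaternary carbon C10. It opens to an acyclic aldehyde carrying an (E)-allylboronate, and closure is an intramolecular allylboration.
3. Enabling feature: inside the cyclohexane, HO–C9H–C10(CH3)(CH=CH2) is a homoallylic alcohol, and O–C6H–C5H–C4(=CH2) repeats the motif. The 1,4-dioxygenated ring with two adjacent alkenyl-bearing carbons (C5, C10) is therefore the retron of two successive allylations by one 1,2-bis(boronate).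
4. C5–C6 comes from the first allylboration of a C6 aldehyde. That aldehyde holds C6–C9, C11 and C12 and is made from L-malate by Fráter–Seebach alkylation. Its partner is the bis(boronate) made by enantioselective diboration of a (Z)-triene, itself built from propyne, a vinyl unit and a 2-bromoallyl unit.
5. Ring order: cyclohexane (step 13), γ-lactone (step 14), oxirane (step 18).

Key step: step 13

Remark on locants (elemanolide numbering):
- C10 is the quaternary ring carbon, bearing the C14 methyl and the C1=C2 vinyl.
- C5 is the ring CH bearing the C4 side chain; C3 is that chain's CH2 and C15 its oxygenated carbon.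
- C6 is the acyloxy carbon.
- C7 and C8 are the lactone ring-fusion carbons; C8 bears O.
- C9 is the carbinol carbon.
- C11, C12 and C13 are the lactone α-carbon, carbonyl and exocyclic methylene.

Assumption: the ligand enantiomer in step 9 is taken as the one that gives the (S)-configured C–B centre. The aminomethyl-bearing lactone carbon made in step 15 is an inconsequential epimer mixture and is drawn without configuration.

**Step 1**
Reactants: 1 dimethyl (S)-malate; 2 tert-butyl bromoacetate
Product: 3 3-tert-butyl 1,2-dimethyl (1S,2R)-1-hydroxypropane-1,2,3-tricarboxylate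
Conditions: LiN(SiMe3)2 (2.2 equiv), THF, −78 → −20 °C; then 2, −78 → −10 °C
Reagents that add atoms: none
Why: Fráter–Seebach alkylation, in which the chelated lithium alkoxide–enolate of the β-hydroxy ester is alkylated anti to the carbinol substituent, so the malate centre (later C8) sets the new centre (later C7) as (2R).

**Step 2**
Reactants: 3
Product: 4 4-tert-butyl 1-methyl (2R)-2-[(1S)-1,2-dihydroxyethyl]butanedioate
Conditions: BH3·SMe2 (1.05 equiv), NaBH4 (5 mol %), THF, 0 °C → rt; MeOH quench
Reagents that add atoms: none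
Why: Chelation-directed borane reduction, in which the borate formed at the free hydroxyl delivers hydride only to the adjacent α-hydroxy ester, so the other methyl ester, the tert-butyl ester and both stereocentres stay untouched.

**Step 3**
Reactants: 4
Product: 5 4-tert-butyl 1-methyl (2R)-2-[(1S)-1,2-bis(triethylsilyloxy)ethyl]butanedioate
Conditions: Et3SiCl (2.5 equiv), imidazole, CH2Cl2, 0 °C
Reagents that add atoms: chlorotriethylsilane, CC[Si](Cl)(CC)CC
Why: Standard silyl ether formation, carried out at once on the crude diol so that lactonisation of the primary hydroxyl onto the methyl ester cannot compete.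

**Step 4**
Reactants: 5
Product: 6 tert-butyl (3R,4S)-3-formyl-4,5-bis(triethylsilyloxy)pentanoate
Conditions: iBu2AlH (1.1 equiv), CH2Cl2, −78 °C; aq. potassium sodium tartrate
Reagents that add atoms: none
Why: Partial ester reduction, in which the aluminium hemiacetal of the methyl ester persists at −78 °C and the tert-butyl ester is too hindered to react, so the α-stereocentre is carried into the aldehyde under non-basic conditions.

**Step 5**
Reactants: 7 propyne
Product: 9 2-[(Z)-2-bromoprop-1-enyl]-4,4,5,5-tetramethyl-1,3,2-dioxaborolane, via (Z)-2-bromopropenyldibromoborane 8 (not isolated)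
Conditions: BBr3, CH2Cl2, −78 °C → rt; then pinacol, −78 °C → rt
Reagents that add atoms: boron tribromide, BrB(Br)Br; pinacol, CC(C)(O)C(C)(C)O
Why: syn-Bromoboration of a terminal alkyne puts bromine on the internal carbon and boron cis to it on the terminal carbon, which fixes the (Z)-geometry of the later C10=C5 alkene.

**Step 6**
Reactants: 9; 10 vinylmagnesium bromide
Product: 12 2-[(1Z)-2-methylbuta-1,3-dienyl]-4,4,5,5-tetramethyl-1,3,2-dioxaborolane, via vinylzinc bromide 11 (not isolated)
Conditions: 10, ZnBr2, THF, 0 °C; then 9, PdCl2(DPEphos) (2 mol %), THF, rt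
Reagents that add atoms: zinc bromide, [Zn+2].[Br-].[Br-] (atoms end only in intermediate 11)
Why: Negishi coupling at the C–Br bond proceeds with retention of alkene geometry and, being base-free, leaves the pinacol boronate for the next coupling.

**Step 7**
Reactants: 13 2-bromoprop-2-en-1-ol
Product: 14 (2-bromoallyloxy)(tert-butyl)diphenylsilane
Conditions: tBuPh2SiCl, imidazole, CH2Cl2, rt
Reagents that add atoms: tert-butylchlorodiphenylsilane, CC(C)(C)[Si](Cl)(c1ccccc1)c1ccccc1
Why: Standard silylation; the acid-stable silyl ether is chosen to survive the later trifluoroacetic acid step.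

**Step 8**
Reactants: 12; 14
Product: 15 tert-butyl{[(3Z)-4-methyl-2-methylidenehexa-3,5-dienyl]oxy}diphenylsilane
Conditions: Pd(PPh3)4 (5 mol %), aq. NaOH, THF, rt → 40 °C
Reagents that add atoms: none
Why: Suzuki–Miyaura coupling with retention at both alkenyl partners gives the (Z)-triene, and the mild temperature keeps the 6π electrocyclisation of the (Z)-hexatriene out of reach.

**Step 9**
Reactants: 15
Product: 16 (2S,3Z)-1,2-bis(pinacolatoboryl)-3-methyl-5-methylidene-6-(tert-butyldiphenylsilyloxy)hex-3-ene
Conditions: B2pin2 (1.05 equiv), Pt(dba)3 (3 mol %), TADDOL-derived phenylphosphonite ligand (3,5-diisopropylphenyl groups, 6 mol %), THF, 60 °C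
Reagents that add atoms: bis(pinacolato)diboron, CC1(C)OB(OC1(C)C)B1OC(C)(C)C(C)(C)O1
Why: Platinum-catalysed enantioselective 1,2-diboration of a cis-substituted 1,3-diene, in which the (Z)-substituent blocks the s-cis conformer needed for 1,4-addition, the monosubstituted vinyl reacts ahead of the 1,1-disubstituted alkene, and the chiral phosphonite sets the secondary C–B centre as (S).

**Step 10**
Reactants: 6; 16
Product: 18 tert-butyl (3S,4R,5R,6E)-3-[(1S)-1,2-bis(triethylsilyloxy)ethyl]-5-[3-(tert-butyldiphenylsilyloxy)prop-1-en-2-yl]-4-hydroxy-6-methyl-8-(pinacolatoboryl)oct-6-enoate, via O-boryl adduct 17 (not isolated)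
Conditions: 16 (1.2 equiv), toluene, rt → 45 °C; aq. NaHCO3 work-up
Reagents that add atoms: none
Why: Type-one allylboration through a chair Zimmerman–Traxler transition state, in which the (S)-C–B centre delivers the allyl unit suprafacially, the CH2Bpin group sits equatorial to avoid the axial (Z)-substituent and so gives the (E)-trisubstituted allylboronate, the (Z)-geometry gives the syn C5/C6 pair, and this reagent control overrides the weak bias of the α-branched aldehyde.

**Step 11**
Reactants: 18
Product: 19 the C6 isobutyrate of 18 (3S,4R,5R,6E; side chain 1S)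
Conditions: (iPrCO)2O, DMAP, Et3N, CH2Cl2, rt
Reagents that add atoms: isobutyric anhydride, CC(C)C(=O)OC(=O)C(C)C
Why: DMAP-catalysed acylation of the only free hydroxyl installs the ester of the target early, which blocks C6–O from any later lactonisation and removes the need to tell C6–OH from C9–OH.

**Step 12**
Reactants: 19
Product: 20 the primary (C9) alcohol obtained from 19 by loss of the primary triethylsilyl group
Conditions: PPTS (0.2 equiv), MeOH/CH2Cl2 (1:4), −10 → 0 °C
Reagents that add atoms: none
Why: Acid-catalysed methanolysis distinguishes the unhindered primary triethylsilyl ether from the secondary one, the tert-butyldiphenylsilyl ether, the esters and the pinacol boronate.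

**Step 13**
Reactants: 20
Product: 23 cyclohexanol core (C9 hydroxyl and C10 vinyl equatorial; C10 methyl and C8 triethylsilyloxy axial; C5 alkenyl arm; C6 isobutyrate and C7 tert-butyl acetate arm equatorial), via silyloxy aldehyde 21 (not isolated), via O-boryl cyclohexanol 22 (not isolated)
Conditions: Dess–Martin periodinane (1.3 equiv), CH2Cl2 (0.005 M), 0 °C → rt, then 35 °C; aq. Na2S2O3/NaHCO3 work-up
Reagents that add atoms: none
Why: Dess–Martin oxidation of the only free hydroxyl gives the α-silyloxy aldehyde 21, whose carbonyl oxygen binds the tethered pinacol boronate so that the γ,γ-disubstituted (E)-allyl unit adds through a closed six-membered Zimmerman–Traxler transition state with allylic transposition, forming the C9–C10 bond, the quaternary carbon, the vinyl group and the carbinol in one event (borate 22 is hydrolysed on work-up). The closest known reaction types are the intramolecular allylboration set off by liberation of an aldehyde and the second stage of the diene diboration/double allylation route to cyclohexane-1,4-diols. The cyclohexane closes in the 6-exo-trig mode at the carbonyl through a trans-decalin-like pair of fused chairs (the forming carbocycle and the boron-containing ring). C10 is fixed by the configurationally stable (E)-alkene, which puts the ring chain equatorial and the methyl axial in the boron chair, and C9 by the equatorial place of the aldehyde substituent, so that hydroxyl and vinyl come out trans-diequatorial and the hydroxyl cis to the methyl. The absolute sense follows from the existing centres, because only one carbocyclic chair keeps the C5, C6 and C7 arms equatorial (C8 silyl ether axial), whereas the ring-flipped alternative carries three axial groups. The step needs chemoselective oxidation (secured by protection of every other oxygen), ring closure ahead of intermolecular allylation (secured by dilution and the six-membered tether) and retention of alkene geometry (secured by the pinacol boronate, which undergoes no 1,3-boron shift at this temperature).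

**Step 14**
Reactants: 23
Product: 25 (3aS,4R,5S,6S,7R,7aS)-5-[3-(tert-butyldiphenylsilyloxy)prop-1-en-2-yl]-6-ethenyl-7-hydroxy-6-methyl-2-oxooctahydro-1-benzofuran-4-yl 2-methylpropanoate, via hydroxy acid 24 (not isolated)
Conditions: CF3CO2H/CH2Cl2 (1:4), 0 °C → rt
Reagents that add atoms: none
Why: Acidolysis removes the tert-butyl ester and the secondary triethylsilyl ether, and the axial C8 hydroxyl then closes onto the cis equatorial acetic acid arm (5-exo-trig lactonisation), which is the only γ-lactone possible because C6–O is acylated and C9–OH is 1,3-diequatorial to the arm.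

**Step 15**
Reactants: 25
Product: 26 the α-(dimethylaminomethyl) lactone derived from 25 (ring configuration unchanged; new α-carbon as epimer mixture)
Conditions: LiN(SiMe3)2 (2.2 equiv), THF, −78 °C; CH2=NMe2+ I−, −78 °C → rt
Reagents that add atoms: N,N-dimethylmethyleneiminium iodide (Eschenmoser's salt), C=[N+](C)C.[I-]
Why: Mannich-type aminomethylation of the lactone enolate, in which the first equivalent of base is consumed by C9–OH and the second removes the more acidic and more accessible lactone CH2 proton rather than the hindered tertiary C–H of the isobutyrate.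

**Step 16**
Reactants: 26
Product: 28 (3aS,4R,5S,6S,7R,7aS)-5-[3-(tert-butyldiphenylsilyloxy)prop-1-en-2-yl]-6-ethenyl-7-hydroxy-6-methyl-3-methylidene-2-oxooctahydro-1-benzofuran-4-yl 2-methylpropanoate, via trimethylammonium iodide 27 (not isolated)
Conditions: MeI, THF/MeOH, rt; then aq. NaHCO3, CH2Cl2, rt
Reagents that add atoms: iodomethane, CI (atoms end only in intermediate 27)
Why: Quaternisation followed by mild E1cB (Hofmann-type) elimination gives the exocyclic methylene and erases the α-carbon epimers, under conditions that spare the isobutyrate.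

**Step 17**
Reactants: 28
Product: 29 (3aS,4R,5S,6S,7R,7aS)-6-ethenyl-7-hydroxy-5-(3-hydroxyprop-1-en-2-yl)-6-methyl-3-methylidene-2-oxooctahydro-1-benzofuran-4-yl 2-methylpropanoate
Conditions: HF·pyridine, pyridine, THF, 0 °C → rt
Reagents that add atoms: none
Why: Buffered fluoride desilylation frees the primary allylic alcohol without the basicity that could add to or isomerise the methylene lactone.

**Step 18**
Reactants: 29
Product: 30 (3aS,4S,5S,6S,7R,7aS)-6-ethenyl-7-hydroxy-5-[(2S)-2-(hydroxymethyl)oxiran-2-yl]-6-methyl-3-methylidene-2-oxooctahydro-1-benzofuran-4-yl 2-methylpropanoate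
Conditions: Ti(OiPr)4 (0.3 equiv), L-(+)-diethyl tartrate (0.36 equiv), tBuOOH (2 equiv), 4 Å molecular sieves, CH2Cl2, −20 °C
Reagents that add atoms: tert-butyl hydroperoxide, CC(C)(C)OO
Why: Sharpless asymmetric epoxidation, in which the titanium tartrate binds the primary allylic alcohol and L-(+)-tartrate delivers oxygen in the (S)-2-substituted-glycidol sense to set C4, while the vinyl group (only homoallylic to a hindered hydroxyl) and the electron-poor methylene lactone are left alone.

**Step 19**
Reactants: 30
Product: 31 (3aS,4S,5S,6S,7R,7aS)-6-ethenyl-5-[(2R)-2-formyloxiran-2-yl]-7-hydroxy-6-methyl-3-methylidene-2-oxooctahydro-1-benzofuran-4-yl 2-methylpropanoate (target)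
Conditions: TEMPO (0.1 equiv), PhI(OAc)2 (1.2 equiv), CH2Cl2, rt
Reagents that add atoms: none
Why: Oxoammonium (TEMPO) oxidation selects the primary alcohol over the neopentyl secondary C9–OH and stops at the aldehyde, whose α-carbon is quaternary and cannot epimerise (the descriptor changes from S to R only by priority).

**Compound list**
1 | dimethyl (S)-malate | COC(=O)C[C@H](O)C(=O)OC | starting material
2 | tert-butyl bromoacetate | CC(C)(C)OC(=O)CBr | starting material
3 | 3-tert-butyl 1,2-dimethyl (1S,2R)-1-hydroxypropane-1,2,3-tricarboxylate | COC(=O)[C@H](CC(=O)OC(C)(C)C)[C@H](O)C(=O)OC | intermediate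
4 | 4-tert-butyl 1-methyl (2R)-2-[(1S)-1,2-dihydroxyethyl]butanedioate | COC(=O)[C@H](CC(=O)OC(C)(C)C)[C@H](O)CO | intermediate
5 | 4-tert-butyl 1-methyl (2R)-2-[(1S)-1,2-bis(triethylsilyloxy)ethyl]butanedioate | COC(=O)[C@H](CC(=O)OC(C)(C)C)[C@H](O[Si](CC)(CC)CC)CO[Si](CC)(CC)CC | intermediate
6 | tert-butyl (3R,4S)-3-formyl-4,5-bis(triethylsilyloxy)pentanoate | O=C[C@H](CC(=O)OC(C)(C)C)[C@H](O[Si](CC)(CC)CC)CO[Si](CC)(CC)CC | intermediate
7 | propyne | CC#C | starting material
8 | (Z)-(2-bromoprop-1-enyl)dibromoborane | Br/C(C)=C\B(Br)Br | intermediate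
9 | 2-[(Z)-2-bromoprop-1-enyl]-4,4,5,5-tetramethyl-1,3,2-dioxaborolane | Br/C(C)=C\B1OC(C)(C)C(C)(C)O1 | intermediate
10 | vinylmagnesium bromide | C=C[Mg]Br | starting material
11 | vinylzinc bromide | C=C[Zn]Br | intermediate
12 | 2-[(1Z)-2-methylbuta-1,3-dienyl]-4,4,5,5-tetramethyl-1,3,2-dioxaborolane | C=C/C(C)=C\B1OC(C)(C)C(C)(C)O1 | intermediate
13 | 2-bromoprop-2-en-1-ol | OCC(Br)=C | starting material
14 | (2-bromoallyloxy)(tert-butyl)diphenylsilane | C=C(Br)CO[Si](c1ccccc1)(c1ccccc1)C(C)(C)C | intermediate
15 | (Z)-triene silyl ether | C=C/C(C)=C\C(=C)CO[Si](c1ccccc1)(c1ccccc1)C(C)(C)C | intermediate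
16 | (2S,3Z)-1,2-bis(boronate) | CC1(C)OB(C[C@H](B2OC(C)(C)C(C)(C)O2)/C(C)=C\C(=C)CO[Si](c2ccccc2)(c2ccccc2)C(C)(C)C)OC1(C)C | intermediate
17 | O-boryl adduct of the first allylboration | CC1(C)OB(C/C=C(\C)[C@H](C(=C)CO[Si](c2ccccc2)(c2ccccc2)C(C)(C)C)[C@@H](OB2OC(C)(C)C(C)(C)O2)[C@H](CC(=O)OC(C)(C)C)[C@H](O[Si](CC)(CC)CC)CO[Si](CC)(CC)CC)OC1(C)C | intermediate
18 | C6 alcohol with (E)-allylboronate | CC1(C)OB(C/C=C(\C)[C@H](C(=C)CO[Si](c2ccccc2)(c2ccccc2)C(C)(C)C)[C@@H](O)[C@H](CC(=O)OC(C)(C)C)[C@H](O[Si](CC)(CC)CC)CO[Si](CC)(CC)CC)OC1(C)C | intermediate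
19 | C6 isobutyrate | CC1(C)OB(C/C=C(\C)[C@H](C(=C)CO[Si](c2ccccc2)(c2ccccc2)C(C)(C)C)[C@@H](OC(=O)C(C)C)[C@H](CC(=O)OC(C)(C)C)[C@H](O[Si](CC)(CC)CC)CO[Si](CC)(CC)CC)OC1(C)C | intermediate
20 | C9 primary alcohol | CC1(C)OB(C/C=C(\C)[C@H](C(=C)CO[Si](c2ccccc2)(c2ccccc2)C(C)(C)C)[C@@H](OC(=O)C(C)C)[C@H](CC(=O)OC(C)(C)C)[C@H](O[Si](CC)(CC)CC)CO)OC1(C)C | intermediate
21 | C9 α-silyloxy aldehyde | CC1(C)OB(C/C=C(\C)[C@H](C(=C)CO[Si](c2ccccc2)(c2ccccc2)C(C)(C)C)[C@@H](OC(=O)C(C)C)[C@H](CC(=O)OC(C)(C)C)[C@H](O[Si](CC)(CC)CC)C=O)OC1(C)C | intermediate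
22 | O-boryl cyclohexanol | C=C[C@@]1(C)[C@H](C(=C)CO[Si](c2ccccc2)(c2ccccc2)C(C)(C)C)[C@@H](OC(=O)C(C)C)[C@H](CC(=O)OC(C)(C)C)[C@H](O[Si](CC)(CC)CC)[C@@H]1OB2OC(C)(C)C(C)(C)O2 | intermediate
23 | cyclohexanol core | C=C[C@@]1(C)[C@H](C(=C)CO[Si](c2ccccc2)(c2ccccc2)C(C)(C)C)[C@@H](OC(=O)C(C)C)[C@H](CC(=O)OC(C)(C)C)[C@H](O[Si](CC)(CC)CC)[C@@H]1O | intermediate
24 | C8,C9-diol acid | C=C[C@@]1(C)[C@H](C(=C)CO[Si](c2ccccc2)(c2ccccc2)C(C)(C)C)[C@@H](OC(=O)C(C)C)[C@H](CC(=O)O)[C@H](O)[C@@H]1O | intermediate
25 | cis-fused γ-lactone | C=C[C@@]1(C)[C@H](C(=C)CO[Si](c2ccccc2)(c2ccccc2)C(C)(C)C)[C@@H](OC(=O)C(C)C)[C@@H]2CC(=O)O[C@@H]2[C@@H]1O | intermediate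
26 | α-(dimethylaminomethyl) lactone | C=C[C@@]1(C)[C@H](C(=C)CO[Si](c2ccccc2)(c2ccccc2)C(C)(C)C)[C@@H](OC(=O)C(C)C)[C@@H]2C(CN(C)C)C(=O)O[C@@H]2[C@@H]1O | intermediate
27 | trimethylammonium iodide | C=C[C@@]1(C)[C@H](C(=C)CO[Si](c2ccccc2)(c2ccccc2)C(C)(C)C)[C@@H](OC(=O)C(C)C)[C@@H]2C(C[N+](C)(C)C)C(=O)O[C@@H]2[C@@H]1O.[I-] | intermediate
28 | α-methylene lactone silyl ether | C=C[C@@]1(C)[C@H](C(=C)CO[Si](c2ccccc2)(c2ccccc2)C(C)(C)C)[C@@H](OC(=O)C(C)C)[C@@H]2C(=C)C(=O)O[C@@H]2[C@@H]1O | intermediate
29 | allylic alcohol | C=C[C@@]1(C)[C@H](C(=C)CO)[C@@H](OC(=O)C(C)C)[C@@H]2C(=C)C(=O)O[C@@H]2[C@@H]1O | intermediate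
30 | epoxy alcohol | C=C[C@@]1(C)[C@H]([C@]2(CO)CO2)[C@@H](OC(=O)C(C)C)[C@@H]2C(=C)C(=O)O[C@@H]2[C@@H]1O | intermediate
31 | CNP0127398.1 | C=C[C@@]1(C)[C@H]([C@]2(C=O)CO2)[C@@H](OC(=O)C(C)C)[C@@H]2C(=C)C(=O)O[C@@H]2[C@@H]1O | target

**Step count and risks**

Total step count: 19. Longest linear sequence: 14 (steps 1–4 then 10–19; the branch 5, 6, 8, 9 then 10–19 is equally long).

**Step 13.**
- What may go wrong: closure may be slowed by the developing 1,3-diaxial contact between the C10 methyl and the C8 silyloxy group. The aldehyde would then have time to epimerise at C8, and the boronate time to react intermolecularly or be lost by protodeboronation.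
- Fallback (sets out from 19, comes back at 23):
  - The C–B bond is oxidised with NaBO3·4H2O in THF/water to the (E)-allylic alcohol F1.
  - F1 is converted with MsCl, LiCl and 2,4,6-collidine in DMF into the (E)-allylic chloride F2.
  - The primary triethylsilyl ether of F2 is oxidised directly under Swern conditions to the chloro aldehyde F3.
  - The same C9–C10 bond is closed by a Nozaki–Hiyama allylation with CrCl2 and catalytic LiI in THF at high dilution. Here divalent chromium reverses the polarity of the allylic chloride, and the γ-carbon attacks the aldehyde through the same chair-like arrangement to give 23.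

**Step 10.**
- What may go wrong: the bimolecular addition of a hindered secondary boronate to an α-branched aldehyde may be slow. During that time the primary allylboronate product could add to a second aldehyde or be lost on silica, and facial selectivity could erode.
- Fallback (sets out from 6 and 16, comes back at 19):
  - The addition is run with excess 16, and crude 17 is oxidised at once with NaOH/H2O2 to the robust 1,5-diol F4.
  - Both hydroxyls are esterified with isobutyric anhydride and DMAP to the bis(isobutyrate) F5. Its C6 ester is that of the target and its allylic ester is a leaving group.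
  - Allylic borylation under catalysis by zerovalent palladium (Pd2(dba)3, B2pin2, DMSO, 50 °C) replaces only the allylic ester by Bpin, at the unhindered terminus and with retention of the (E)-geometry. This gives 19.

**Step 15.**
- What may go wrong: competing enolisation of the isobutyrate, or incomplete enolisation of the lactone beside the C9 alkoxide, would lead to aminomethylation at the wrong ester or to recovered material.
- Fallback (sets out from 25, comes back at 28):
  - Carboxylation under thermodynamic control with MeOMgOCO2Me in DMF at 120 °C gives, after acidification, the α-carboxy lactone F6. Only a CH2 group can end as the chelated magnesium enolate, so the isobutyrate is not carboxylated.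
  - Decarboxylative Mannich methylenation of F6 (aq. formaldehyde, Et2NH, AcOH/NaOAc) gives 28 directly.

**Further compounds**
F1 | step 13 | (E)-allylic alcohol (C2–OH, C6 isobutyrate, bis-triethylsilyl ether) | OC/C=C(\C)[C@H](C(=C)CO[Si](c1ccccc1)(c1ccccc1)C(C)(C)C)[C@@H](OC(=O)C(C)C)[C@H](CC(=O)OC(C)(C)C)[C@H](O[Si](CC)(CC)CC)CO[Si](CC)(CC)CC
F2 | step 13 | (E)-allylic chloride | ClC/C=C(\C)[C@H](C(=C)CO[Si](c1ccccc1)(c1ccccc1)C(C)(C)C)[C@@H](OC(=O)C(C)C)[C@H](CC(=O)OC(C)(C)C)[C@H](O[Si](CC)(CC)CC)CO[Si](CC)(CC)CC
F3 | step 13 | chloro aldehyde | ClC/C=C(\C)[C@H](C(=C)CO[Si](c1ccccc1)(c1ccccc1)C(C)(C)C)[C@@H](OC(=O)C(C)C)[C@H](CC(=O)OC(C)(C)C)[C@H](O[Si](CC)(CC)CC)C=O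
F4 | step 10 | 1,5-diol (C2–OH and C6–OH) | OC/C=C(\C)[C@H](C(=C)CO[Si](c1ccccc1)(c1ccccc1)C(C)(C)C)[C@@H](O)[C@H](CC(=O)OC(C)(C)C)[C@H](O[Si](CC)(CC)CC)CO[Si](CC)(CC)CC
F5 | step 10 | bis(isobutyrate) | CC(C)C(=O)OC/C=C(\C)[C@H](C(=C)CO[Si](c1ccccc1)(c1ccccc1)C(C)(C)C)[C@@H](OC(=O)C(C)C)[C@H](CC(=O)OC(C)(C)C)[C@H](O[Si](CC)(CC)CC)CO[Si](CC)(CC)CC
F6 | step 15 | α-carboxy lactone | C=C[C@@]1(C)[C@H](C(=C)CO[Si](c2ccccc2)(c2ccccc2)C(C)(C)C)[C@@H](OC(=O)C(C)C)[C@@H]2C(C(=O)O)C(=O)O[C@@H]2[C@@H]1O
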